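## Retrosynthetic overview
1. The quinones come last. The target is made from the corresponding bis(hydroquinone dimethyl ether) by oxidative demethylation. No ring is built: both six-membered rings are bought as hydroquinone and carried in parallel.
2. The two aryl–CH2 bonds come from a meso diiodo diester and two geranyl acetates (arylzinc plus pi-allylpalladium). Geranyl acetate is built from a C6 bromide, acetylide, AlMe3 and CH2O, and syn-carboalumination sets the E alkene.
3. Key step: a two-fold oxidative 1,2-aryl shift turns a 1,4-diaryl-1,4-diketone into the 2,3-diarylsuccinate. It makes both aryl–C(alpha) bonds and both stereocentres, and base equilibration with crystallisation then gives the meso ester.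
4. The diketone comes from succinyl chloride and two 1,4-dimethoxybenzenes (Friedel–Crafts). Chelation-controlled demethylation frees the phenol that steers iodine to the carbon that later carries geranyl.

Assumption: the two stereocentres carry identical substituents and opposite descriptors (2S,3R = 2R,3S). The SMILES therefore encodes the achiral meso diastereomer, and the stereochemical task is relative configuration (meso against the C2-symmetric racemate) plus two E alkenes.

## Route

Step 1
Reactants: 1 hydroquinone
Product: 2 1,4-dimethoxybenzene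
Conditions: MeI (2.5 equiv), K2CO3 (3 equiv), acetone, reflux
Reagents that add atoms: iodomethane, CI
Why: Double Williamson ether synthesis masks the hydroquinone as the dimethyl ether, which tolerates acid and organometallics and is reopened to the quinone only in the last step.

Step 2
Reactants: 2 1,4-dimethoxybenzene (2.1 equiv); 3 succinyl chloride
Product: 5 1,4-bis(2-hydroxy-5-methoxyphenyl)butane-1,4-dione, via tetramethoxy diketone 4 (not isolated)
Conditions: AlCl3 (5 equiv), CH2Cl2, 0 °C to reflux; 1 M HCl quench
Reagents that add atoms: none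
Why: Two-fold Friedel–Crafts acylation gives a single regioisomer because all four free positions of 2 are equivalent, and chelation-controlled AlCl3 ether cleavage in the same flask then removes only the methoxy group ortho to each carbonyl.

Step 3
Reactants: 5 1,4-bis(2-hydroxy-5-methoxyphenyl)butane-1,4-dione
Product: 7 1,4-bis(3-iodo-2,5-dimethoxyphenyl)butane-1,4-dione, via diiodo bisphenol 6 (not isolated)
Conditions: NIS (2.1 equiv), TFA (10 mol%), MeCN, rt, dark; then K2CO3 and MeI (6 equiv each, the succinimide formed is N-methylated as well), same flask, 45 °C, sealed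
Reagents that add atoms: N-iodosuccinimide, O=C1CCC(=O)N1I; iodomethane, CI
Why: Electrophilic aromatic iodination goes ortho to the free phenol (its para position is blocked by OMe, and C3 is also meta to the acyl group), which fixes the 1,2,3,5 pattern of the later 2,6-disubstituted quinone, and Williamson O-methylation then restores the dimethyl ether.

Step 4
Reactants: 7 1,4-bis(3-iodo-2,5-dimethoxyphenyl)butane-1,4-dione
Product: 11 dimethyl (2R,3S)-2,3-bis(3-iodo-2,5-dimethoxyphenyl)butanedioate (meso), via bis(dimethyl ketal) 8 (not isolated), via ketal ester 9 (not isolated), via racemic diester 10 (not isolated)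
Conditions: HC(OMe)3/MeOH (1:1), H2SO4 (2 equiv), rt, 1 h; PhI(OAc)2 (2.3 equiv), 0 to 40 °C; NaHCO3 wash, crude into MeOH, NaOMe (0.3 equiv), reflux, slow cooling to 0 °C, filter
Reagents that add atoms: trimethyl orthoformate, COC(OC)OC; methanol (co-solvent, exchanges with the ketal methoxy groups), CO
Why: Proposed new method: a two-fold oxidative 1,2-aryl shift of a 1,4-diaryl-1,4-diketone to a 2,3-diarylsuccinate, not yet shown for this substrate class; each ketal (8, then 9) ionises to its methyl enol ether, the trivalent iodine reagent bonds to the alpha carbon, methanol re-forms the ketal, and the aryl group moves from the ketal carbon to the alpha carbon through a bridged phenonium ion as PhI leaves, the dimethoxycarbenium ion then losing a methyl group to acetate to give the ester, so both aryl–C(alpha) bonds and both stereocentres form in one flask; NaOMe-catalysed enolisation then funnels the 10/11 mixture, because the centrosymmetric meso ester 11 (aryl anti to aryl and ester anti to ester in one conformer) should be the more stable and far less soluble isomer and crystallise out (crystallisation-induced diastereomer transformation); closest known reaction type: the PhI(OAc)2 or Tl(NO3)3 oxidative rearrangement of alkyl aryl ketones and 3-aroylpropanoates in HC(OMe)3/MeOH to 2-arylalkanoates and arylsuccinates.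

Step 5
Reactants: 12 5-bromo-2-methylpent-2-ene; 13 lithium acetylide–ethane-1,2-diamine complex (LiC≡CH·H2NCH2CH2NH2)
Product: 14 6-methylhept-5-en-1-yne
Conditions: DMSO, 10 °C to rt; distil
Reagents that add atoms: none
Why: SN2 alkylation of acetylide on a primary homoallylic bromide in a dipolar aprotic solvent.

Step 6
Reactants: 14 6-methylhept-5-en-1-yne
Product: 18 geranyl acetate, (2E)-3,7-dimethylocta-2,6-dien-1-yl acetate, via alkenylalane 15 (not isolated), via lithium alanate 16 (not isolated), via alkoxyalanate 17 (not isolated)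
Conditions: AlMe3 (2 equiv), Cp2ZrCl2 (20 mol%), CH2Cl2, rt; volatiles off, THF/hexane, n-BuLi (1 equiv), −78 to 0 °C; (CH2O)n, rt; Ac2O (3 equiv), DMAP (10 mol%), 0 °C to rt
Reagents that add atoms: trimethylaluminium, C[Al](C)C; paraformaldehyde (as formaldehyde), C=O; acetic anhydride, CC(=O)OC(C)=O
Why: Negishi zirconium-catalysed carboalumination adds Me and Al syn with Al at the terminus (E trisubstituted alkene, typically at least 98:2), the alanate adds to formaldehyde with retention of geometry, and the aluminium alkoxide is acetylated in situ.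

Step 7
Reactants: 11 meso diiodo diester; 18 geranyl acetate (2.4 equiv)
Product: 20 dimethyl (2R,3S)-2,3-bis{3-[(2E)-3,7-dimethylocta-2,6-dien-1-yl]-2,5-dimethoxyphenyl}butanedioate (meso), via bis(arylzinc iodide) 19 (not isolated)
Conditions: Zn dust (6 equiv, activated), LiCl (3 equiv), THF, 40 °C, decant from excess Zn; 18, Pd(PPh3)4 (5 mol%), THF, rt
Reagents that add atoms: none
Why: LiCl-promoted zinc insertion into the aryl–iodine bonds gives weakly basic arylzinc reagents that leave the esters and their alpha protons alone, and Negishi-type allyl–aryl coupling through the pi-allylpalladium complex joins aryl to the unsubstituted allyl terminus with retention of the E geometry, the two stereocentres being untouched.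

Step 8
Reactants: 20 meso bis(geranyl) tetramethoxy diester
Product: 21 dimethyl (2R,3S)-2,3-bis{5-[(2E)-3,7-dimethylocta-2,6-dien-1-yl]-3,6-dioxocyclohexa-1,4-dien-1-yl}butanedioate (meso, target)
Conditions: (NH4)2Ce(NO3)6 (4.6 equiv), MeCN/H2O (3:1), 0 °C, 20 min
Reagents that add atoms: water, O
Why: Oxidative demethylation of hydroquinone dimethyl ethers by tetravalent cerium (two one-electron oxidations per ring, water attacks the oxygenated ring carbons and methanol leaves) is faster than attack on trisubstituted alkenes, and the cold acidic medium does not enolise the two stereocentres.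

## Compound list
1 | hydroquinone | Oc1ccc(O)cc1 | starting material
2 | 1,4-dimethoxybenzene | COc1ccc(OC)cc1 | intermediate
3 | succinyl chloride | O=C(Cl)CCC(=O)Cl | starting material
4 | 1,4-bis(2,5-dimethoxyphenyl)butane-1,4-dione | COc1ccc(OC)c(c1)C(=O)CCC(=O)c1cc(OC)ccc1OC | intermediate (not isolated)
5 | 1,4-bis(2-hydroxy-5-methoxyphenyl)butane-1,4-dione | COc1ccc(O)c(c1)C(=O)CCC(=O)c1cc(OC)ccc1O | intermediate
6 | 1,4-bis(2-hydroxy-3-iodo-5-methoxyphenyl)butane-1,4-dione | COc1cc(I)c(O)c(c1)C(=O)CCC(=O)c1cc(OC)cc(I)c1O | intermediate (not isolated)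
7 | 1,4-bis(3-iodo-2,5-dimethoxyphenyl)butane-1,4-dione | COc1cc(I)c(OC)c(c1)C(=O)CCC(=O)c1cc(OC)cc(I)c1OC | intermediate
8 | 1,1,4,4-tetramethoxy-1,4-bis(3-iodo-2,5-dimethoxyphenyl)butane | COc1cc(I)c(OC)c(c1)C(OC)(OC)CCC(OC)(OC)c1cc(OC)cc(I)c1OC | intermediate (not isolated)
9 | methyl 2,4-bis(3-iodo-2,5-dimethoxyphenyl)-4,4-dimethoxybutanoate (racemic, S drawn) | COC(=O)[C@@H](CC(OC)(OC)c1cc(OC)cc(I)c1OC)c1cc(OC)cc(I)c1OC | intermediate (not isolated)
10 | dimethyl 2,3-bis(3-iodo-2,5-dimethoxyphenyl)butanedioate, C2-symmetric diastereomer (racemic, 2S,3S drawn) | COC(=O)[C@H](c1cc(OC)cc(I)c1OC)[C@H](C(=O)OC)c1cc(OC)cc(I)c1OC | intermediate (not isolated)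
11 | dimethyl (2R,3S)-2,3-bis(3-iodo-2,5-dimethoxyphenyl)butanedioate (meso) | COC(=O)[C@H](c1cc(OC)cc(I)c1OC)[C@@H](C(=O)OC)c1cc(OC)cc(I)c1OC | intermediate
12 | 5-bromo-2-methylpent-2-ene | CC(C)=CCCBr | starting material
13 | lithium acetylide–ethane-1,2-diamine complex | [Li]C#C.NCCN | starting material
14 | 6-methylhept-5-en-1-yne | C#CCCC=C(C)C | intermediate
15 | [(1E)-2,6-dimethylhepta-1,5-dien-1-yl]dimethylalane | C[Al](C)/C=C(\C)CCC=C(C)C | intermediate (not isolated)
16 | lithium butyl[(1E)-2,6-dimethylhepta-1,5-dien-1-yl]dimethylalanate | [Li+].CCCC[Al-](C)(C)/C=C(\C)CCC=C(C)C | intermediate (not isolated)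
17 | lithium butyl(geranyloxy)dimethylalanate | [Li+].CCCC[Al-](C)(C)OC/C=C(\C)CCC=C(C)C | intermediate (not isolated)
18 | geranyl acetate | CC(=O)OC/C=C(\C)CCC=C(C)C | intermediate
19 | dimethyl (2R,3S)-2,3-bis[3-(iodozincio)-2,5-dimethoxyphenyl]butanedioate | COC(=O)[C@H](c1cc(OC)cc([Zn]I)c1OC)[C@@H](C(=O)OC)c1cc(OC)cc([Zn]I)c1OC | intermediate (not isolated)
20 | dimethyl (2R,3S)-2,3-bis{3-[(2E)-3,7-dimethylocta-2,6-dien-1-yl]-2,5-dimethoxyphenyl}butanedioate (meso) | COC(=O)[C@H](c1cc(OC)cc(C/C=C(\C)CCC=C(C)C)c1OC)[C@@H](C(=O)OC)c1cc(OC)cc(C/C=C(\C)CCC=C(C)C)c1OC | intermediate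
21 | dimethyl (2R,3S)-2,3-bis{5-[(2E)-3,7-dimethylocta-2,6-dien-1-yl]-3,6-dioxocyclohexa-1,4-dien-1-yl}butanedioate (meso) | COC(=O)[C@H](C1=CC(=O)C=C(C/C=C(\C)CCC=C(C)C)C1=O)[C@@H](C(=O)OC)C1=CC(=O)C=C(C/C=C(\C)CCC=C(C)C)C1=O | target

## Count and risks
Total step count: 8. Longest linear sequence: 6 (steps 1, 2, 3, 4, 7, 8). Steps 5 and 6 form the side branch.

**Step 4 (the proposed new step).**
- Acid may close 7 or 8 to the 2,5-diarylfuran (Paal–Knorr).
- The alpha-iodanyl intermediate may lose PhI and a proton to give the enedione.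
- Migration may be slow because the methoxy group between iodine and the side chain is twisted out of conjugation.
- The oxidant may attack the electron-rich rings of 9 to 11.

The fallback uses only known reaction types and makes the central bond separately. It sets out from 2. Friedel–Crafts acetylation with acetyl chloride and AlCl3 gives 2,5-dimethoxyacetophenone F1, which is demethylated in the same flask to 2-hydroxy-5-methoxyacetophenone F2. NIS then gives 2-hydroxy-3-iodo-5-methoxyacetophenone F3, and MeI/K2CO3 gives 3-iodo-2,5-dimethoxyacetophenone F4. The established oxidative 1,2-aryl shift of an aryl methyl ketone (PhI(OAc)2, H2SO4, HC(OMe)3) gives methyl (3-iodo-2,5-dimethoxyphenyl)acetate F5. Oxidative enolate homocoupling (LiN(i-Pr)2, THF, −78 °C, then I2, 0.5 equiv) gives 10 plus 11. The same NaOMe equilibration brings the route back at 11.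

**Step 7.**
- The double zinc insertion may stop half way.
- The arylzinc may be protonated.
- The pi-allyl complex may leak to the branched or Z product.

The fallback forms the benzyl–vinyl bond instead of the aryl–allyl bond, so no allyl complex is involved. It sets out from 11 and 14. Stille hydroxymethylation (Bu3SnCH2OH, Pd(PPh3)4, dioxane, 90 °C) gives the meso bis(benzylic alcohol) F6. SOCl2 (CH2Cl2, 0 °C) gives the meso bis(benzylic chloride) F7. Coupling with alkenylalane 15, made from 14 as in step 6, under zerovalent nickel catalysis (NiCl2(PPh3)2 reduced with n-BuLi, THF, rt) comes back at 20.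

**Step 8.**
- The oxidant may touch the four alkenes.
- The doubly activated alpha C–H of the product may tautomerise during a slow reaction.

The fallback reverses the order, so the side chains never meet the oxidant. It sets out from 11 and 18. (NH4)2Ce(NO3)6 in MeCN/H2O converts 11 into the meso bis(iodoquinone) F8. Separately, 18 is converted with (Bu3Sn)2 and Pd(PPh3)4 into geranyltributylstannane F9. Stille coupling of F8 with F9 (Pd2(dba)3, AsPh3, CuI, DMF, rt, neutral) comes back at 21.

## Further compounds
F1 | step 4 | 1-(2,5-dimethoxyphenyl)ethanone | CC(=O)c1cc(OC)ccc1OC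
F2 | step 4 | 1-(2-hydroxy-5-methoxyphenyl)ethanone | CC(=O)c1cc(OC)ccc1O
F3 | step 4 | 1-(2-hydroxy-3-iodo-5-methoxyphenyl)ethanone | CC(=O)c1cc(OC)cc(I)c1O
F4 | step 4 | 1-(3-iodo-2,5-dimethoxyphenyl)ethanone | CC(=O)c1cc(OC)cc(I)c1OC
F5 | step 4 | methyl 2-(3-iodo-2,5-dimethoxyphenyl)acetate | COC(=O)Cc1cc(OC)cc(I)c1OC
F6 | step 7 | dimethyl (2R,3S)-2,3-bis[3-(hydroxymethyl)-2,5-dimethoxyphenyl]butanedioate | COC(=O)[C@H](c1cc(OC)cc(CO)c1OC)[C@@H](C(=O)OC)c1cc(OC)cc(CO)c1OC
F7 | step 7 | dimethyl (2R,3S)-2,3-bis[3-(chloromethyl)-2,5-dimethoxyphenyl]butanedioate | COC(=O)[C@H](c1cc(OC)cc(CCl)c1OC)[C@@H](C(=O)OC)c1cc(OC)cc(CCl)c1OC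
F8 | step 8 | dimethyl (2R,3S)-2,3-bis(5-iodo-3,6-dioxocyclohexa-1,4-dien-1-yl)butanedioate | COC(=O)[C@H](C1=CC(=O)C=C(I)C1=O)[C@@H](C(=O)OC)C1=CC(=O)C=C(I)C1=O
F9 | step 8 | tributyl[(2E)-3,7-dimethylocta-2,6-dien-1-yl]stannane | CCCC[Sn](CCCC)(CCCC)C/C=C(\C)CCC=C(C)C
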